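**Retrosynthetic overview**
1. The bridging γ-lactone is closed last: the C3′–O bond comes from opening a 3′,8′-epoxide with the C-7a′ acid, then the C-8′ alcohol is oxidised to the ketone.
2. The ring A butenolide comes from an enol triflate by Sonogashira coupling and silver-catalysed 5-exo cycloisomerisation.
3. Key step: an intramolecular Diels–Alder reaction of a bis-diene on a trans-disubstituted ring A closes the cyclopentane and ring B together (C7a′–C3a′ and C4′–C5′), instead of joining two phthalide halves across C6–C3′/C7–C7a′.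
4. The two dienes come from a Still–Gennari olefination (C-7 arm) and a vinyl ketone/Wittig sequence (C-6 arm).
5. Ring order: ring A (organocatalytic Michael/Knoevenagel, then anti Michael addition) → cyclopentane + ring B → butenolide → bridging lactone.

Assumption: the SMILES is read literally, i.e. (6S,7S,3′R,3a′S,7a′S) with H-6 and H-7 anti; ring A is then trans-fused to the lactone-bridged cyclopentane, a very strained arrangement, so the bridge is closed last by a strain-releasing step.

Locants in the text are those of the dimer: unit A carries C-1 to C-11, unit B the primed set. Monocycle names use their own ring numbering.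

**Step 1**
Reactants: 1 3-[(tert-butyldimethylsilyl)oxy]propanal; 2 methyl 3-oxopent-4-enoate
Product: 4 methyl (3S)-3-{[(tert-butyldimethylsilyl)oxy]methyl}-6-oxocyclohex-1-ene-1-carboxylate, via keto aldehyde 3 (not isolated)
Conditions: (R)-α,α-diphenylprolinol trimethylsilyl ether (10 mol %), PhCO2H (10 mol %), toluene, 0 °C; then piperidinium acetate (20 mol %), 4 Å MS, rt
Reagents that add atoms: none
Why: Enamine-catalysed Michael addition of 1 to the vinyl ketone of 2 from the unshielded enamine face sets the future C-6 (R in 3), and intramolecular Knoevenagel condensation of the aldehyde with the β-keto ester methylene closes ring A (the centre becomes S in 4 by a priority change only).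

**Step 2**
Reactants: 4 enone ester; 5 methyl bis(2,2,2-trifluoroethyl)phosphonoacetate
Product: 7 methyl (5S,6R)-6-{1-[bis(2,2,2-trifluoroethoxy)phosphoryl]-2-methoxy-2-oxoethyl}-5-{[(tert-butyldimethylsilyl)oxy]methyl}-2-[(trifluoromethanesulfonyl)oxy]cyclohex-1-ene-1-carboxylate, via sodium enolate 6 (not isolated)
Conditions: 5, NaH, THF, 0 °C; add 4, −78 → −20 °C; then Tf2O, −78 °C
Reagents that add atoms: trifluoromethanesulfonic anhydride, O=S(=O)(OS(=O)(=O)C(F)(F)F)C(F)(F)F
Why: Michael addition of the soft phosphonoacetate anion to the doubly activated alkylidene β-keto ester occurs anti to the pseudo-equatorial C-6 substituent, which sets C-7 trans to C-6, and the resulting β-keto ester enolate is O-sulfonylated in the same flask.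

**Step 3**
Reactants: 7 enol triflate phosphonate; 8 acrolein
Product: 9 methyl (5S,6S)-5-{[(tert-butyldimethylsilyl)oxy]methyl}-6-[(2Z)-1-methoxy-1-oxopenta-2,4-dien-2-yl]-2-[(trifluoromethanesulfonyl)oxy]cyclohex-1-ene-1-carboxylate
Conditions: KN(SiMe3)2, 18-crown-6, THF, −78 °C; then acrolein, −78 °C
Reagents that add atoms: none
Why: Still–Gennari variant of the Horner–Wadsworth–Emmons olefination gives the (Z)-enoate under kinetic control, so the new vinyl group sits cis to the ester and trans to ring A as the later cycloaddition needs; no stereocentre is touched.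

**Step 4**
Reactants: 9 silyl ether dienoate
Product: 10 methyl (5S,6S)-5-(hydroxymethyl)-6-[(2Z)-1-methoxy-1-oxopenta-2,4-dien-2-yl]-2-[(trifluoromethanesulfonyl)oxy]cyclohex-1-ene-1-carboxylate
Conditions: HF·pyridine, THF/pyridine, 0 °C → rt
Reagents that add atoms: none
Why: Fluoride-mediated desilylation of the primary silyl ether; the enol triflate, both esters and the diene are inert to buffered HF.

**Step 5**
Reactants: 10 primary alcohol
Product: 11 methyl (5S,6S)-5-formyl-6-[(2Z)-1-methoxy-1-oxopenta-2,4-dien-2-yl]-2-[(trifluoromethanesulfonyl)oxy]cyclohex-1-ene-1-carboxylate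
Conditions: Dess–Martin periodinane, CH2Cl2, 0 °C → rt
Reagents that add atoms: none
Why: Dess–Martin oxidation under neutral conditions; C-6 is now α to the aldehyde but its trans relation to C-7 is also the thermodynamic one.

**Step 6**
Reactants: 11 aldehyde; 12 vinylmagnesium bromide
Product: 13 methyl (5S,6S)-5-(1-hydroxyprop-2-en-1-yl)-6-[(2Z)-1-methoxy-1-oxopenta-2,4-dien-2-yl]-2-[(trifluoromethanesulfonyl)oxy]cyclohex-1-ene-1-carboxylate
Conditions: CH2=CHMgBr (1.1 equiv), THF, −78 °C; then H2O
Reagents that add atoms: none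
Why: Grignard 1,2-addition to the aldehyde, which at −78 °C is far more electrophilic than the hindered esters or the enol triflate; the carbinol forms as an epimer mixture that is oxidised away in the next step.

**Step 7**
Reactants: 13 allylic alcohol
Product: 14 methyl (5S,6S)-6-[(2Z)-1-methoxy-1-oxopenta-2,4-dien-2-yl]-5-(prop-2-enoyl)-2-[(trifluoromethanesulfonyl)oxy]cyclohex-1-ene-1-carboxylate
Conditions: Dess–Martin periodinane, CH2Cl2, 0 °C; used cold at once
Reagents that add atoms: none
Why: Dess–Martin oxidation of the allylic alcohol to the vinyl ketone; the α-centre C-6 can only equilibrate towards the wanted trans-diequatorial arrangement.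

**Step 8**
Reactants: 14 vinyl ketone; 15 butyl(triphenyl)phosphonium bromide
Product: 16 methyl (5S,6S)-5-[(3E)-hepta-1,3-dien-3-yl]-6-[(2Z)-1-methoxy-1-oxopenta-2,4-dien-2-yl]-2-[(trifluoromethanesulfonyl)oxy]cyclohex-1-ene-1-carboxylate
Conditions: 15, NaN(SiMe3)2, THF, 0 °C; then 14, −78 → 0 °C
Reagents that add atoms: none
Why: Wittig olefination of the ketone with the non-stabilised butylidene ylide gives the 2-substituted diene as an E/Z mixture (E drawn; both serve because C-8′ later becomes a ketone), after which C-6 is no longer enolisable.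

**Step 9**
Reactants: 16 bis-diene
Product: 17 tricyclic diester (6S,7S,3a′R,7a′R) with cyclopentane and ring B closed
Conditions: toluene (5 mM), 2,6-di-tert-butyl-4-methylphenol (cat.), 150 °C, sealed tube, 24 h
Reagents that add atoms: none
Why: Intramolecular Diels–Alder reaction (1,3,8-nonatriene type) of the (Z)-dienoate with the terminal vinyl group across the trans-diequatorial tether; the rotamer with H-7 eclipsing C7a′=C7′ (A(1,3) strain) and the tether anti to the diene body gives the trans-fused cyclopentane and ring B, setting quaternary C-7a′ (ester anti to H-7) and C-3a′ in one step.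

**Step 10**
Reactants: 17 tricyclic enol triflate; 18 1-pentyne
Product: 19 tricyclic enyne diester (6S,7S,3a′R,7a′R)
Conditions: 18, PdCl2(PPh3)2 (5 mol %), CuI (10 mol %), Et3N, THF, rt
Reagents that add atoms: none
Why: Sonogashira coupling of the β-(triflyloxy) enoate installs C-3 and the chain of the future butylidene; no stereocentre is involved.

**Step 11**
Reactants: 19 enyne diester
Product: 21 butenolide acid (6S,7S,3a′R,7a′R), via diacid 20 (not isolated)
Conditions: LiOH·H2O, THF/MeOH/H2O, 60 °C; then HCl (pH 3); then AgNO3 (10 mol %), acetone, rt, dark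
Reagents that add atoms: lithium hydroxide, [Li+].[OH-]
Why: Saponification of both methyl esters, then silver-catalysed 5-exo-dig cycloisomerisation of the conjugated acid onto the alkyne, where anti oxymetalation fixes the (Z)-butylidene; the quaternary C-7a′ acid cannot reach the alkyne and stays free.

**Step 12**
Reactants: 21 butenolide acid
Product: 23 8′-hydroxy bridged lactone (6S,7S,3′R,3a′S,7a′S), via epoxy acid 22 (not isolated)
Conditions: mCPBA (1.05 equiv), CH2Cl2, −20 → 0 °C; then camphorsulfonic acid (20 mol %), 0 °C → rt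
Reagents that add atoms: 3-chloroperoxybenzoic acid, OOC(=O)c1cccc(Cl)c1
Why: Prilezhaev epoxidation of the most electron-rich alkene (the exocyclic trisubstituted butylidene), then acid-catalysed 5-exo epoxide-opening lactonisation at the tertiary carbon; the oxygen can only arrive on the face carrying the acid, which sets C-3′ as R, and the release of epoxide strain pays for the strained bridge.

**Step 13**
Reactants: 23 8′-hydroxy lactone
Product: 24 target CNP0423313.2
Conditions: Dess–Martin periodinane, CH2Cl2, rt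
Reagents that add atoms: none
Why: Dess–Martin oxidation of the secondary alcohol to the butanoyl ketone under neutral conditions that leave both lactones and the enol ether untouched; C-3′ is quaternary, so nothing can epimerise.

**Compound list**
1 | 3-[(tert-butyldimethylsilyl)oxy]propanal | O=CCCO[Si](C)(C)C(C)(C)C | starting material
2 | methyl 3-oxopent-4-enoate (Nazarov reagent) | C=CC(=O)CC(=O)OC | starting material
3 | methyl (6R)-7-[(tert-butyldimethylsilyl)oxy]-6-formyl-3-oxoheptanoate | O=C[C@@H](CO[Si](C)(C)C(C)(C)C)CCC(=O)CC(=O)OC | intermediate (not isolated)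
4 | methyl (3S)-3-{[(tert-butyldimethylsilyl)oxy]methyl}-6-oxocyclohex-1-ene-1-carboxylate | COC(=O)C1=C[C@@H](CO[Si](C)(C)C(C)(C)C)CCC1=O | intermediate
5 | methyl bis(2,2,2-trifluoroethyl)phosphonoacetate | COC(=O)CP(=O)(OCC(F)(F)F)OCC(F)(F)F | starting material
6 | sodium enolate of the (5S,6R) Michael adduct of 4 and 5 (phosphonate carbon epimers) | [Na+].COC(=O)C1=C([O-])CC[C@H](CO[Si](C)(C)C(C)(C)C)[C@H]1C(C(=O)OC)P(=O)(OCC(F)(F)F)OCC(F)(F)F | intermediate (not isolated)
7 | methyl (5S,6R)-6-{1-[bis(2,2,2-trifluoroethoxy)phosphoryl]-2-methoxy-2-oxoethyl}-5-{[(tert-butyldimethylsilyl)oxy]methyl}-2-[(trifluoromethanesulfonyl)oxy]cyclohex-1-ene-1-carboxylate (phosphonate carbon epimers) | COC(=O)C1=C(OS(=O)(=O)C(F)(F)F)CC[C@H](CO[Si](C)(C)C(C)(C)C)[C@H]1C(C(=O)OC)P(=O)(OCC(F)(F)F)OCC(F)(F)F | intermediate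
8 | acrolein (prop-2-enal) | C=CC=O | starting material
9 | methyl (5S,6S)-5-{[(tert-butyldimethylsilyl)oxy]methyl}-6-[(2Z)-1-methoxy-1-oxopenta-2,4-dien-2-yl]-2-[(trifluoromethanesulfonyl)oxy]cyclohex-1-ene-1-carboxylate | COC(=O)C1=C(OS(=O)(=O)C(F)(F)F)CC[C@H](CO[Si](C)(C)C(C)(C)C)[C@H]1/C(C(=O)OC)=C/C=C | intermediate
10 | methyl (5S,6S)-5-(hydroxymethyl)-6-[(2Z)-1-methoxy-1-oxopenta-2,4-dien-2-yl]-2-[(trifluoromethanesulfonyl)oxy]cyclohex-1-ene-1-carboxylate | COC(=O)C1=C(OS(=O)(=O)C(F)(F)F)CC[C@H](CO)[C@H]1/C(C(=O)OC)=C/C=C | intermediate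
11 | methyl (5S,6S)-5-formyl-6-[(2Z)-1-methoxy-1-oxopenta-2,4-dien-2-yl]-2-[(trifluoromethanesulfonyl)oxy]cyclohex-1-ene-1-carboxylate | COC(=O)C1=C(OS(=O)(=O)C(F)(F)F)CC[C@H](C=O)[C@H]1/C(C(=O)OC)=C/C=C | intermediate
12 | vinylmagnesium bromide | C=C[Mg]Br | starting material
13 | methyl (5S,6S)-5-(1-hydroxyprop-2-en-1-yl)-6-[(2Z)-1-methoxy-1-oxopenta-2,4-dien-2-yl]-2-[(trifluoromethanesulfonyl)oxy]cyclohex-1-ene-1-carboxylate (carbinol epimers) | COC(=O)C1=C(OS(=O)(=O)C(F)(F)F)CC[C@H](C(O)C=C)[C@H]1/C(C(=O)OC)=C/C=C | intermediate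
14 | methyl (5S,6S)-6-[(2Z)-1-methoxy-1-oxopenta-2,4-dien-2-yl]-5-(prop-2-enoyl)-2-[(trifluoromethanesulfonyl)oxy]cyclohex-1-ene-1-carboxylate | COC(=O)C1=C(OS(=O)(=O)C(F)(F)F)CC[C@H](C(=O)C=C)[C@H]1/C(C(=O)OC)=C/C=C | intermediate
15 | butyl(triphenyl)phosphonium bromide | CCCC[P+](c1ccccc1)(c1ccccc1)c1ccccc1.[Br-] | starting material
16 | methyl (5S,6S)-5-[(3E)-hepta-1,3-dien-3-yl]-6-[(2Z)-1-methoxy-1-oxopenta-2,4-dien-2-yl]-2-[(trifluoromethanesulfonyl)oxy]cyclohex-1-ene-1-carboxylate (E drawn, Z isomer also formed) | COC(=O)C1=C(OS(=O)(=O)C(F)(F)F)CC[C@H](/C(=C/CCC)C=C)[C@H]1/C(C(=O)OC)=C/C=C | intermediate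
17 | tricyclic diester (6S,7S,3a′R,7a′R): ring A enol triflate with C-1 methyl ester, cyclopentane trans-fused to ring A and to cyclohexene ring B, C-7a′ methyl ester, exocyclic 3′-butylidene with propyl syn to C-3a′ | COC(=O)C1=C(OS(=O)(=O)C(F)(F)F)CC[C@H]2[C@H]1[C@@]1(C(=O)OC)C=CCC[C@@H]1/C2=C\CCC | intermediate
18 | 1-pentyne | C#CCCC | starting material
19 | tricyclic enyne diester (6S,7S,3a′R,7a′R): as 17 with pent-1-ynyl at C-3a in place of the triflate | COC(=O)C1=C(C#CCCC)CC[C@H]2[C@H]1[C@@]1(C(=O)OC)C=CCC[C@@H]1/C2=C\CCC | intermediate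
20 | tricyclic enyne diacid (6S,7S,3a′R,7a′R) | OC(=O)C1=C(C#CCCC)CC[C@H]2[C@H]1[C@@]1(C(=O)O)C=CCC[C@@H]1/C2=C\CCC | intermediate (not isolated)
21 | butenolide acid (6S,7S,3a′R,7a′R): ring A fused to the (Z)-3-butylidene butenolide, free C-7a′ carboxylic acid, exocyclic 3′-butylidene | CCC/C=C1\OC(=O)C2=C1CC[C@H]1[C@H]2[C@@]2(C(=O)O)C=CCC[C@@H]2/C1=C\CCC | intermediate
22 | 3′,8′-epoxide of 21 (6S,7S,3a′S,7a′S; same spatial arrangement as 21, epoxide epimers) | CCC/C=C1\OC(=O)C2=C1CC[C@H]1[C@H]2[C@@]2(C(=O)O)C=CCC[C@@H]2C13OC3CCC | intermediate (not isolated)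
23 | 8′-hydroxy bridged lactone (6S,7S,3′R,3a′S,7a′S; C-8′ epimers) | CCC/C=C1\OC(=O)C2=C1CC[C@H]1[C@H]2[C@@]23C=CCC[C@@H]2[C@]1(C(O)CCC)OC3=O | intermediate
24 | CNP0423313.2, (6S,7S,3′R,3a′S,7a′S) | CCC/C=C1\OC(=O)C2=C1CC[C@H]1[C@H]2[C@@]23C=CCC[C@@H]2[C@]1(C(=O)CCC)OC3=O | target

**Totals, risks and fallbacks**
Total steps: 13. Longest linear sequence: 13 (from 1).

Most likely to fail, first: step 12. The lactone bridge has to span a cyclopentane that is trans-fused to ring A, so the epoxide may rearrange or open at C-8′ instead of being captured at C-3′. The fallback sets out from 21. The epoxy acid 22 is made as before but steered with MgBr2·OEt2 into a Meinwald 1,2-hydride shift, giving the 3′-H butanoyl keto acid F3. The C3′–O bond is then closed oxidatively with PhI(OH)OTs in CH2Cl2 at 40 °C: the ketone is α-lactonised through its trivalent-iodine enolonium, with the carboxylate delivered from the only face it can reach. This comes back to the route at 24.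

Second: step 9. Four diastereomeric cycloadducts are possible; the inside ester may favour the cis-fused transition state, and a 1,5-hydrogen shift in the heptadienyl unit can compete at 150 °C.

Third: step 1. Intermolecular Knoevenagel condensation of 2 with the aldehyde can compete with the Michael addition, and the γ-acidic C-6 of 4 can lose enantiopurity. The fallback sets out from 1. Michael addition to methyl vinyl ketone with the same catalyst, followed by aldol condensation, gives (4S)-4-{[(tert-butyldimethylsilyl)oxy]methyl}cyclohex-2-en-1-one F1. α-Iodination (I2, pyridine, CH2Cl2) gives (4S)-2-iodo-4-{[(tert-butyldimethylsilyl)oxy]methyl}cyclohex-2-en-1-one F2. Methoxycarbonylation (CO 1 atm, MeOH, Pd(OAc)2, PPh3, Et3N) comes back at 4.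

**Further compounds**
F1 | step 1 | (4S)-4-{[(tert-butyldimethylsilyl)oxy]methyl}cyclohex-2-en-1-one | O=C1C=C[C@@H](CO[Si](C)(C)C(C)(C)C)CC1
F2 | step 1 | (4S)-2-iodo-4-{[(tert-butyldimethylsilyl)oxy]methyl}cyclohex-2-en-1-one | O=C1C(I)=C[C@@H](CO[Si](C)(C)C(C)(C)C)CC1
F3 | step 12 | keto acid (6S,7S,3a′R,7a′R; C-3′ epimers): as 21 with C-3′ bearing H and a butanoyl group | CCC/C=C1\OC(=O)C2=C1CC[C@H]1[C@H]2[C@@]2(C(=O)O)C=CCC[C@@H]2C1C(=O)CCC
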